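The runs are simulated with made-up constants; scatter was added.

Tuesday's run, in which the enzyme E turns the substrate D into the product X, cannot be first order in D: between 2.50 min and 5.00 min X gains 33 percentage points, more than the 28.6% of the first 2.50 min.

| flask | D | E | remark | time |
|---|---|---|---|---|
| Tuesday's | 0.050 M | 20 µM | run made earlier |  |
| Sunday's | 0.050 M | 13 µM | run made earlier |  |
| Wednesday's | 0.050 M | 30 µM | run made earlier |  |
| Friday's | 0.025 M | 20 µM | run made earlier |  |
| north-east | 0.050 M | 20 µM | everything together in a closed stirred flask, run for 6.0 min | 6.0 min |
| south-east | 0.050 M | 20 µM | a single well-mixed tank run continuously and read at steady state, 6.0 min in it on average |  |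
| south | 0.050 M (fed, over 6.00 min) | 20 µM | all but D at the start; D goes in evenly over 6.00 min, the run ends at 6.0 min | 6.0 min |

- Tuesday's (time / min: X / %): 0.333: 5.3; 1.00: 9.9; 1.50: 17.1; 2.50: 28.6; 4.00: 46.6; 5.00: 61.2; 6.00: 71.2
- Sunday's (time / min: X / %): 0.667: 4.8; 1.33: 10.2; 2.00: 14.3; 3.00: 21.3; 4.00: 30.5; 5.00: 39.6
- Wednesday's (time / min: X / %): 0.417: 6.2; 0.667: 11.6; 0.833: 15.4; 1.33: 23.8; 2.00: 35.4; 3.00: 53.0; 5.00: 83.0
- Friday's (time / min: X / %): 1.00: 23.2; 2.00: 45.6; 3.00: 63.8; 4.00: 78.5; 5.00: 85.2

(each reading ± 1 percentage point)

1. the set-up with the highest amount of X at the outlet or at the end, in percent of the D put in ("none" if the first two lie within 2 percentage points) (north-east / south-east / south / none)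
2. amount of X at the outlet or at the end, in percent of the D put in, north-east
3. amount of X at the outlet or at the end, in percent of the D put in, south-east
4. amount of X at the outlet or at the end, in percent of the D put in, south

- the stated concentrations are those of everything mixed, before any reaction; amounts are the same in each set-up
- the numbers in the tables scatter by 1 percentage point (one standard deviation)
- the feed brings no volume worth counting
- the earlier runs were made in a closed, stirred flask

So the rate looks flat in D (zero order), and Wednesday's run at 3.00 min gives 294 /min as the flat turnover, the D turned per E per minute. Sunday's run, with less E than Wednesday's, reads 305 /min at 5.00 min, close to it, so the rate follows E.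

Integrating a flat rate gives X = turnover × E × time. For the closed north-east flask this reckoning gives 70.7% of the charge.

But Friday's run, around 0.0164 M of D, reads a turnover of 280 /min. At that turnover the south-east tank, 6.0 min on average, gives 67.2% in this reckoning, less than its figure for north-east, and leaves 0.0164 M of D, about Friday's D.

In south the feed of 0.00833 M/min is more than the flat rate of 0.00589 M/min, so D builds up from nothing. Its first minutes pass at low D, and this reckoning puts south below 70.7% without giving a figure.

The forecast names north-east, with 71.5% in north-east, 65% in south-east and 55% in south, the last since “the feed outruns the rate and the early rate is low”. Its north-east stands above the reckoning here, its south-east below.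

The flasks give 70.6% in north-east, 66.0% in south-east and 54.5% in south, so north-east is highest.

    D + E → X + E, rate k1*[D]*[E]/(1 + ([D]/Km1) + ([D]/Ksi1)^2) (0.0950 M, 29.0 mM, k = 410 /M/s)

 The neighbouring flask takes north-east with 0.085 M of D, the same E and the same time. The flat turnover 294 /min gives it 41.6% of its charge, but it yields 31.6%, with 68% of its D still there, and its turnover, averaged over the 6.0 min, is 224 /min, less than 294 /min.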